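The route rests on opening ring C at O1–C2 and C3–C4, the two bonds that tie the cis C2(ring B)–C3(ring D) diaryl unit to phloroglucinol ring A. An acid-catalysed inverse-demand hetero-Diels–Alder reaction between a ring A ortho-quinone methide and a Z-stilbene makes both bonds, closes ring C and sets C2 and C3 in one operation; the C4 methylene left behind is oxidised afterwards. The precursor is a Z-1,2-diarylethene that links a benzylated catechol (ring B) to C8'' of per-benzylated (2S)-naringenin, whose C4'' carbonyl is left unmasked so that ring D is a poorer donor than ring B.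

Key step: step 8

Remark (stereochemistry): the target descriptors were re-derived as C2 R, C3 R (aryl groups cis) and C2'' S, so the alkene must be Z; the structures are mutually consistent and none needed correction.
Remark (design): a C4'' ketal was considered and rejected. A ketalised ring D would be a 2,4,6-trialkoxyphenyl donor stronger than ring B and could reverse the regiochemistry of the cycloaddition. The free, conjugated C4'' carbonyl deactivates ring D, and it removes two steps and any late acid treatment of the epimerisable C3 centre.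
Assumption: the sense of facial induction of the chiral phosphoric acid on this substrate cannot be predicted with confidence; the (R) antipode is written and the matched antipode would be fixed in a pilot run with both.

Step 1
Reactants: 1 (2S)-naringenin
Product: 2 (2S)-5,7-bis(benzyloxy)-2-[4-(benzyloxy)phenyl]chroman-4-one
Conditions: BnOH (4.5 equiv), PPh3 (4.5 equiv), DIAD (4.5 equiv), THF, 0 °C → rt, then 40 °C
Reagents that add atoms: benzyl alcohol, OCc1ccccc1
Why: Mitsunobu etherification should alkylate all three phenols (the hydrogen-bonded 5''-OH last, hence the excess and gentle warming) without carbonate or hydride base, so the base-triggered ring opening to the chalcone that would racemise C2'' is avoided and the S configuration of naringenin is carried through.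

Step 2
Reactants: 2 (2S)-5,7-bis(benzyloxy)-2-[4-(benzyloxy)phenyl]chroman-4-one
Product: 3 (2S)-5,7-bis(benzyloxy)-2-[4-(benzyloxy)phenyl]-8-iodochroman-4-one
Conditions: NIS (1.05 equiv), CF3CO2H (0.2 equiv), MeCN/CH2Cl2, 0 °C → rt, dark
Reagents that add atoms: N-iodosuccinimide, O=C1CCC(=O)N1I
Why: Electrophilic aromatic iodination should go to C8'', which lies between the tied-back ring oxygen and one benzyloxy group and is less hindered than C6'' between two benzyloxy groups, the usual outcome for 5,7-di-O-alkylated flavonoids; the site would be confirmed by HMBC and NOE of the remaining H6''.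

Step 3
Reactants: 4 3,4-bis(benzyloxy)benzaldehyde
Product: 5 1,2-bis(benzyloxy)-4-ethynylbenzene
Conditions: dimethyl (1-diazo-2-oxopropyl)phosphonate (1.3 equiv), K2CO3 (2 equiv), MeOH/THF, 0 °C → rt
Reagents that add atoms: dimethyl (1-diazo-2-oxopropyl)phosphonate, COP(=O)(OC)C(=[N+]=[N-])C(C)=O
Why: Ohira–Bestmann (Seyferth–Gilbert) homologation converts the aryl aldehyde into the terminal alkyne under mild carbonate/methanol conditions that benzyl ethers tolerate.

Step 4
Reactants: 3 (2S)-5,7-bis(benzyloxy)-2-[4-(benzyloxy)phenyl]-8-iodochroman-4-one; 5 1,2-bis(benzyloxy)-4-ethynylbenzene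
Product: 6 (2S)-5,7-bis(benzyloxy)-2-[4-(benzyloxy)phenyl]-8-{[3,4-bis(benzyloxy)phenyl]ethynyl}chroman-4-one
Conditions: Pd(PPh3)2Cl2 (5 mol %), CuI (10 mol %), Et3N/THF (1:2), degassed, 45 °C
Reagents that add atoms: none
Why: Sonogashira coupling of the aryl iodide with the terminal alkyne; triethylamine is too weak a base to enolise the C4'' ketone, so with all phenols capped the C2'' centre is not at risk.

Step 5
Reactants: 6 (2S)-5,7-bis(benzyloxy)-2-[4-(benzyloxy)phenyl]-8-{[3,4-bis(benzyloxy)phenyl]ethynyl}chroman-4-one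
Product: 7 (2S)-5,7-bis(benzyloxy)-2-[4-(benzyloxy)phenyl]-8-{(Z)-2-[3,4-bis(benzyloxy)phenyl]ethenyl}chroman-4-one
Conditions: H2 (1 atm), Pd/CaCO3 poisoned with Pb(OAc)2, quinoline, EtOAc, rt, dark, stopped after one equivalent of H2
Reagents that add atoms: none
Why: Lindlar semihydrogenation delivers both hydrogens to one face of the diarylalkyne on the poisoned palladium surface and so should give the Z-alkene, while benzyl ethers and the aryl ketone are untouched.

Step 6
Reactants: 8 2,4,6-trihydroxybenzaldehyde
Product: 9 2,4-bis(benzyloxy)-6-hydroxybenzaldehyde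
Conditions: BnBr (2.05 equiv), K2CO3 (2.2 equiv), DMF, 0 °C → rt
Reagents that add atoms: benzyl bromide, BrCc1ccccc1
Why: Williamson etherification alkylates the para-hydroxyl and one ortho-hydroxyl, while the second ortho-hydroxyl is then held in a hydrogen bond to the aldehyde and reacts much more slowly.

Step 7
Reactants: 9 2,4-bis(benzyloxy)-6-hydroxybenzaldehyde
Product: 10 3,5-bis(benzyloxy)-2-(hydroxymethyl)phenol
Conditions: NaBH4, THF/MeOH, 0 °C, 20 min; pH 7 phosphate buffer work-up; used crude at once
Reagents that add atoms: none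
Why: Borohydride reduction of the aldehyde gives the salicyl alcohol, which is kept cold, worked up at neutral pH and not chromatographed because this electron-rich alcohol loses water easily.

Step 8
Reactants: 7 (2S)-5,7-bis(benzyloxy)-2-[4-(benzyloxy)phenyl]-8-{(Z)-2-[3,4-bis(benzyloxy)phenyl]ethenyl}chroman-4-one; 10 3,5-bis(benzyloxy)-2-(hydroxymethyl)phenol
Product: 12 (2S)-5,7-bis(benzyloxy)-2-[4-(benzyloxy)phenyl]-8-{(2R,3R)-5,7-bis(benzyloxy)-2-[3,4-bis(benzyloxy)phenyl]chroman-3-yl}chroman-4-one (2,3-cis), via ortho-quinone methide 11 (not isolated)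
Conditions: (R)-TRIP [3,3'-bis(2,4,6-triisopropylphenyl)-1,1'-binaphthyl-2,2'-diyl hydrogen phosphate] (10 mol %), 4 Å MS, PhMe, 0 °C → rt, dark; 10 (1.5 equiv) added over 6 h
Reagents that add atoms: none
Why: The acid ionises the electron-rich salicyl alcohol to the ortho-quinone methide 11, held as a hydrogen-bonded ion pair with the chiral phosphate, and this electron-poor heterodiene adds to the alkene in an asynchronous, suprafacial inverse-demand hetero-Diels–Alder reaction in which the C3–C4 bond leads and the O1–C2 bond follows. The closest known reaction is the chiral Brønsted acid catalysed [4+2] addition of in situ ortho-quinone methides to styrenes that gives 2-arylchromans, applied here to a more hindered Z-1,2-diarylethene. Ring C closes as a six-membered ring in this [4+2] mode, and if the process is stepwise the C2 benzylic cation should be captured by O1 in a 6-exo-trig sense faster than rotation about C2–C3. The cis relation of C2 and C3 comes from the Z geometry of 7 through suprafacial addition, and the (2R,3R) configuration from the chiral phosphate shielding one face of the bound quinone methide; because C2'' is fixed, the adduct from the other alkene face is a diastereomer and can be removed by chromatography. The step needs regioselectivity, secured because the para-benzyloxy group of ring B stabilises positive charge at C2 whereas ring D is twisted by its two ortho substituents and made electron-poor by the conjugated C4'' carbonyl, and chemoselectivity over self-condensation of 11, secured by slow addition of 10.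

Step 9
Reactants: 12 (2S)-5,7-bis(benzyloxy)-2-[4-(benzyloxy)phenyl]-8-{(2R,3R)-5,7-bis(benzyloxy)-2-[3,4-bis(benzyloxy)phenyl]chroman-3-yl}chroman-4-one
Product: 13 C4-hydroxy derivative of 12 (C2 and C3 unchanged, aryl groups cis; mixture of C4 epimers, carried on as such)
Conditions: DDQ (2 equiv), CH2Cl2/H2O (20:1), 0 °C → rt
Reagents that add atoms: water, O
Why: Benzylic oxidation by hydride transfer to DDQ should take place at C4, the position activated by the two ortho and one para oxygen substituents of ring A (the reaction known for benzylated flavan-3-ols), with water adding at C4, whereas ring D is deactivated by its carbonyl; C2 and C3 are untouched and the C4 configuration is irrelevant.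

Step 10
Reactants: 13 C4-hydroxy derivative of 12
Product: 14 (2R,3R)-5,7-bis(benzyloxy)-2-[3,4-bis(benzyloxy)phenyl]-3-{(2S)-5,7-bis(benzyloxy)-2-[4-(benzyloxy)phenyl]-4-oxochroman-8-yl}chroman-4-one
Conditions: Dess–Martin periodinane (1.5 equiv), CH2Cl2, 0 °C → rt; cold Na2S2O3/NaHCO3 quench, rapid filtration through neutral silica
Reagents that add atoms: none
Why: Dess–Martin oxidation converts the secondary benzylic alcohol into the aryl ketone without base, so the now enolisable C3 centre should keep its cis relation to C2.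

Step 11
Reactants: 14 (2R,3R)-5,7-bis(benzyloxy)-2-[3,4-bis(benzyloxy)phenyl]-3-{(2S)-5,7-bis(benzyloxy)-2-[4-(benzyloxy)phenyl]-4-oxochroman-8-yl}chroman-4-one
Product: 15 (2R,3R)-2-(3,4-dihydroxyphenyl)-5,7-dihydroxy-3-[(2S)-5,7-dihydroxy-2-(4-hydroxyphenyl)-4-oxochroman-8-yl]chroman-4-one (CNP0105436.1)
Conditions: H2 (1 atm), Pd(OH)2/C, EtOAc/MeOH (1:1), rt; filtration, neutral reversed-phase purification
Reagents that add atoms: none
Why: Catalytic hydrogenolysis cleaves all seven benzyl ethers under neutral conditions that should neither reduce the hydrogen-bonded aryl ketones nor epimerise C3 or open either flavanone ring.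

Compound list
1 | (2S)-naringenin | O=C1C[C@@H](c2ccc(O)cc2)Oc2cc(O)cc(O)c21 | starting material
2 | (2S)-5,7-bis(benzyloxy)-2-[4-(benzyloxy)phenyl]chroman-4-one | O=C1C[C@@H](c2ccc(OCc3ccccc3)cc2)Oc2cc(OCc3ccccc3)cc(OCc3ccccc3)c21 | intermediate
3 | (2S)-5,7-bis(benzyloxy)-2-[4-(benzyloxy)phenyl]-8-iodochroman-4-one | O=C1C[C@@H](c2ccc(OCc3ccccc3)cc2)Oc2c(I)c(OCc3ccccc3)cc(OCc3ccccc3)c21 | intermediate
4 | 3,4-bis(benzyloxy)benzaldehyde | O=Cc1ccc(OCc2ccccc2)c(OCc2ccccc2)c1 | starting material
5 | 1,2-bis(benzyloxy)-4-ethynylbenzene | C#Cc1ccc(OCc2ccccc2)c(OCc2ccccc2)c1 | intermediate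
6 | (2S)-5,7-bis(benzyloxy)-2-[4-(benzyloxy)phenyl]-8-{[3,4-bis(benzyloxy)phenyl]ethynyl}chroman-4-one | O=C1C[C@@H](c2ccc(OCc3ccccc3)cc2)Oc2c(C#Cc3ccc(OCc4ccccc4)c(OCc4ccccc4)c3)c(OCc3ccccc3)cc(OCc3ccccc3)c21 | intermediate
7 | (2S)-5,7-bis(benzyloxy)-2-[4-(benzyloxy)phenyl]-8-{(Z)-2-[3,4-bis(benzyloxy)phenyl]ethenyl}chroman-4-one | O=C1C[C@@H](c2ccc(OCc3ccccc3)cc2)Oc2c(/C=C\c3ccc(OCc4ccccc4)c(OCc4ccccc4)c3)c(OCc3ccccc3)cc(OCc3ccccc3)c21 | intermediate
8 | 2,4,6-trihydroxybenzaldehyde | O=Cc1c(O)cc(O)cc1O | starting material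
9 | 2,4-bis(benzyloxy)-6-hydroxybenzaldehyde | O=Cc1c(O)cc(OCc2ccccc2)cc1OCc1ccccc1 | intermediate
10 | 3,5-bis(benzyloxy)-2-(hydroxymethyl)phenol | OCc1c(O)cc(OCc2ccccc2)cc1OCc1ccccc1 | intermediate
11 | 3,5-bis(benzyloxy)-6-methylidenecyclohexa-2,4-dien-1-one (ortho-quinone methide) | C=C1C(=O)C=C(OCc2ccccc2)C=C1OCc1ccccc1 | intermediate
12 | (2S)-5,7-bis(benzyloxy)-2-[4-(benzyloxy)phenyl]-8-{(2R,3R)-5,7-bis(benzyloxy)-2-[3,4-bis(benzyloxy)phenyl]chroman-3-yl}chroman-4-one | O=C1C[C@@H](c2ccc(OCc3ccccc3)cc2)Oc2c1c(OCc1ccccc1)cc(OCc1ccccc1)c2[C@H]1Cc2c(OCc3ccccc3)cc(OCc3ccccc3)cc2O[C@H]1c1ccc(OCc2ccccc2)c(OCc2ccccc2)c1 | intermediate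
13 | C4-hydroxy derivative of 12 (C4 epimer mixture, C4 left undefined) | O=C1C[C@@H](c2ccc(OCc3ccccc3)cc2)Oc2c1c(OCc1ccccc1)cc(OCc1ccccc1)c2[C@H]1C(O)c2c(OCc3ccccc3)cc(OCc3ccccc3)cc2O[C@H]1c1ccc(OCc2ccccc2)c(OCc2ccccc2)c1 | intermediate
14 | (2R,3R)-5,7-bis(benzyloxy)-2-[3,4-bis(benzyloxy)phenyl]-3-{(2S)-5,7-bis(benzyloxy)-2-[4-(benzyloxy)phenyl]-4-oxochroman-8-yl}chroman-4-one | O=C1C[C@@H](c2ccc(OCc3ccccc3)cc2)Oc2c1c(OCc1ccccc1)cc(OCc1ccccc1)c2[C@H]1C(=O)c2c(OCc3ccccc3)cc(OCc3ccccc3)cc2O[C@H]1c1ccc(OCc2ccccc2)c(OCc2ccccc2)c1 | intermediate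
15 | (2R,3R)-2-(3,4-dihydroxyphenyl)-5,7-dihydroxy-3-[(2S)-5,7-dihydroxy-2-(4-hydroxyphenyl)-4-oxochroman-8-yl]chroman-4-one | O=C1C[C@@H](c2ccc(O)cc2)Oc2c1c(O)cc(O)c2[C@H]1C(=O)c2c(O)cc(O)cc2O[C@H]1c1ccc(O)c(O)c1 | target

Total step count: 11
Longest linear sequence: 8 steps (steps 1, 2, 4, 5, 8, 9, 10, 11 from (2S)-naringenin)

Steps most likely to fail

Step 8. The hindered Z-alkene may fail to intercept the quinone methide before it self-condenses, or the alkene may isomerise and close stepwise so that the cis relation erodes. The fallback sets out from alkyne 6 and salicyl alcohol 10 and builds the ring on the alkyne instead. Acid (CF3SO3H cat. or Sc(OTf)3, CH2Cl2, 0 °C) should give, by the acid-promoted formal [4+2] addition of ortho-quinone methides to arylalkynes, the 2,3-diaryl-4H-chromene F1, with the ring B donor again placing oxygen at C2. Ionic hydrogenation (Et3SiH, CF3CO2H, CH2Cl2, −20 °C) should then protonate C3 and deliver hydride to the C2 oxocarbenium ion anti to the C3 aryl group. This cis-selective reduction would give compound 12 together with the (2S,3S,2''S) cis-diastereomer F2, which differs in its relation to C2'' and would be separated by chromatography. The fallback comes back to the route at 12.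

Step 9. The cation formed at C4 may lose the C3 proton instead of capturing water, which erases C3, or hydride abstraction may drift to C2–H, C2''–H or the benzyl ether methylenes because the C3 aryl group shields C4. The fallback sets out from aldehyde 9 and stilbene 7 and brings in the C4 oxygen at the aldehyde oxidation level, so that no C–H oxidation is needed. With HC(OMe)3 and the same chiral acid (or Sc(OTf)3) in CH2Cl2, the α-methoxy ortho-quinone methide generated from 9 should add to 7 in the same [4+2] sense and give the 4-methoxychroman F3. A brief exchange of the activated benzylic methoxy group for hydroxyl (pyridinium p-toluenesulfonate, wet acetone, rt) would return to alcohol 13.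

Step 5. The hindered diarylalkyne may be over-reduced to the bibenzyl, or the Z-alkene may isomerise to E on the catalyst. The fallback sets out from alkyne 5 and iodide 3 and fixes the Z geometry before the coupling. Trans-hydroboration of 5 ([Rh(cod)Cl]2, P(iPr)3, Et3N, pinacolborane, cyclohexane, rt) should give the (Z)-styrylboronate F4. A stereoretentive Suzuki–Miyaura coupling of this with 3 (Pd(dppf)Cl2, CsF, THF, 50 °C) would give stilbene 7 directly, without a hydrogenation step.

Further compounds
F1 | step 8 | (2S)-5,7-bis(benzyloxy)-2-[4-(benzyloxy)phenyl]-8-{5,7-bis(benzyloxy)-2-[3,4-bis(benzyloxy)phenyl]-4H-chromen-3-yl}chroman-4-one | O=C1C[C@@H](c2ccc(OCc3ccccc3)cc2)Oc2c1c(OCc1ccccc1)cc(OCc1ccccc1)c2C1=C(c2ccc(OCc3ccccc3)c(OCc3ccccc3)c2)Oc2cc(OCc3ccccc3)cc(OCc3ccccc3)c2C1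
F2 | step 8 | (2S)-5,7-bis(benzyloxy)-2-[4-(benzyloxy)phenyl]-8-{(2S,3S)-5,7-bis(benzyloxy)-2-[3,4-bis(benzyloxy)phenyl]chroman-3-yl}chroman-4-one | O=C1C[C@@H](c2ccc(OCc3ccccc3)cc2)Oc2c1c(OCc1ccccc1)cc(OCc1ccccc1)c2[C@@H]1Cc2c(OCc3ccccc3)cc(OCc3ccccc3)cc2O[C@@H]1c1ccc(OCc2ccccc2)c(OCc2ccccc2)c1
F3 | step 9 | C4-methoxy derivative of 12 (C4 epimer mixture, C4 left undefined) | O=C1C[C@@H](c2ccc(OCc3ccccc3)cc2)Oc2c1c(OCc1ccccc1)cc(OCc1ccccc1)c2[C@H]1C(OC)c2c(OCc3ccccc3)cc(OCc3ccccc3)cc2O[C@H]1c1ccc(OCc2ccccc2)c(OCc2ccccc2)c1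
F4 | step 5 | 2-{(Z)-2-[3,4-bis(benzyloxy)phenyl]ethenyl}-4,4,5,5-tetramethyl-1,3,2-dioxaborolane | CC1(C)OB(/C=C\c2ccc(OCc3ccccc3)c(OCc3ccccc3)c2)OC1(C)C
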